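In this flask each partner that goes ends in homo dimer, decomposed reagent or one of the two products.

    partner → decomposed reagent (k1 = 1.5 × 10⁻⁵ s⁻¹)
    partner + right-handed substrate → right-handed product (k2 = 5.8 × 10⁻⁷ L mol⁻¹ s⁻¹)
    partner + left-handed substrate → left-handed product (k3 = 1.6 × 10⁻⁵ L mol⁻¹ s⁻¹)
    left-handed substrate ⇌ right-handed substrate (k4 = 1.3 × 10⁻⁵ s⁻¹)
    2 partner → homo dimer (k5 = 1.5 × 10⁻⁵ L mol⁻¹ s⁻¹)

left-handed substrate 1.0 M; partner 2.50 M; right-handed substrate 1.0 M; time 15 d

- partner is single-handed; left-handed substrate and right-handed substrate are mirror images of each other, charged as a racemate, each of them at the stated concentration
- a doubled species enters its step squared and goes two at a time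
- the reaction counts as stopped when no species that holds the left-handed substrate and right-handed substrate together changes by six tenths of a point or more over the second half of the time
- run time (flask): 15 d
- the handed part of partner does not stay in what it makes, so the products of the two hands are mirror images too

1. which holds at 15 d: what has brought the reaction to rest, or that it has not come to rest (all of the left-handed substrate has reacted / forward and back rates have come level / it is still moving / the partner has run out first)
2. the left-handed product standing at 15 d, as a percentage of the left-handed substrate and right-handed substrate together charged

Two rates per partner carry this reckoning. Pairing with a second partner takes each partner at 7.50 × 10⁻⁵ s⁻¹ at the charge, and that rate falls as the partner thins. Decomposition and the two substrates, held at their charge, take it at a steady 3.16 × 10⁻⁵ s⁻¹, so the ratio of the two starts at 2.37.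

Other rates can wait. The half-life of racemisation, 0.617 d, is longer than the partner's time, the reciprocal of the two rates added, 0.109 d. The left-handed step is also faster than the right-handed one, by a selectivity factor of 27.6.

Summing the left-handed share as the partner falls gives the left-handed rate constant times the substrate charge, over twice the pairing constant, times the natural logarithm of one plus the ratio. Against both substrates charged, that comes to 32.4 %, the capture yield. The run time is far longer than the partner's time, so this reckoning expects the partner to be used up first, although its charge of 2.50 M is more than the 2.00 M of both substrates together.

The forecast gives the partner has run out first and 28.5 %, holding that “racemisation keeps feeding left-handed substrate at a comparable rate”.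

The simulated flask gives the partner has run out first, with 27.1 % of left-handed product, which is less than the capture yield. In this flask the partner stands at 0 % at 15.0 d, while 72 % of the left-handed substrate remains. For the neighbour flask with 0.62 M of partner, the capture yield comes to 12.3 %, and that flask, keeping 88 % of its left-handed substrate, holds 11.7 % of left-handed product.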